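The amber and grey runs charge 0.13 M and 0.30 M of substrate, yet their summed products at 1.25 d give first-order constants of 0.577 /d and 0.579 /d. I therefore read a first-order activation as the rate-limiting step, with a half-time of 1.20 d.

| flask | substrate | first nucleophile | second nucleophile | protic impurity | remark | time |
|---|---|---|---|---|---|---|
| amber | 0.13 M | 0.30 M | 0.20 M | 4 mM | run made earlier |  |
| grey | 0.30 M | 0.30 M | 0.20 M | 4 mM | run made earlier |  |
| flask | 0.20 M | 0.300 M | 0.200 M | 4.00 mM |  | 8.0 d |

| run | time / d | other capture product / % | target / % |
|---|---|---|---|
| amber | 0.833 | 29.4 | 9.3 |
| amber | 1.25 | 38.8 | 12.6 |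
| amber | 1.67 | 45.4 | 15.6 |
| amber | 2.50 | 54.8 | 21.6 |
| amber | 4.00 | 63.6 | 26.5 |
| amber | 6.00 | 68.1 | 28.6 |
| amber | 10.0 | 69.6 | 30.1 |
| grey | 1.25 | 35.7 | 15.8 |
| grey | 3.00 | 50.8 | 31.5 |
| grey | 4.00 | 53.7 | 36.1 |
| grey | 6.00 | 56.3 | 40.6 |
| grey | 8.00 | 57.1 | 42.0 |
| grey | 10.0 | 56.9 | 42.8 |

(readings scatter by 0.3 percentage points)

1. share of other capture product in other capture product plus target at 1.0 h
2. share of other capture product in other capture product plus target at 15 h
3. share of other capture product in other capture product plus target at 8.0 d



From each end reading I take the losses of both nucleophiles from their products. Amber gives 4.31 and grey 3.44, so by substrate charge the flask lies at 3.95. This is my capture exponent, the logarithm of the fall in each nucleophile counted from its product alone, second over first. It differs between the two runs, so I treat it as an apparent number for this charge and not as a ratio of rate constants.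

At 1.0 h the flask stands far inside one half-time, so I use the exponent from amber's first reading, 5.16. With the charges, that makes the products 3.44 to one, a share of 77.5 %.

At 15 h the flask has used 60.6 mM of substrate. Amber's first reading, after 50.3 mM, shows 76.0 %, which I adopt.

At 8.0 d, 6.67 half-times have passed, so the flask has made 198 mM of products. I start from the share interpolated between the runs, 64.6 %. The target this implies gives, through the exponent, 130 mM of other capture product. Going round once more gives 127 mM. The two rounds swing about the answer, so I take their middle, a share of 64.9 %.

The forecast gives 91 %, 77.5 % and 64.8 %, calling its early value “poorly constrained”.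

The flask gives 80.7 %, 76.9 % and 65.7 %. At 8.00 d it holds 20 % of its second nucleophile, 0.0263 M of dormant form and 0.00400 M of quenched reagent, together 70.0 mM. Putting the computed 34.0 % of target through my exponent leaves 72.5 mM not turned into other capture product.

    second nucleophile ⇌ dormant form (K = 0.650, k = 0.0200 /h)
    substrate → intermediate (k = 0.0240 /h)
    second nucleophile + protic impurity → quenched reagent (k = 56.0 /M/h)
    second nucleophile + intermediate → other capture product (k = 580 /M/h)
    first nucleophile + intermediate → target (k = 89.0 /M/h)

Both earlier runs charged 0.20 M of second nucleophile, so in the neighbour flask with 0.12 M the exponent is an untested carry-over; I keep it as an assumption and start from equal products. Two rounds give 95.3 mM and 97.1 mM of other capture product, a share of 48.6 %. The computed share in that neighbour is 47.8 %.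

Readings and results are calculated for an exercise.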